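The readings stem from a simulated flask from invented constants; the scatter is artificial.

- Hold the left-handed substrate against one line in this kinetic resolution: the excess is c(right-handed substrate) minus c(left-handed substrate), over their sum, so it reaches 90% when c(left-handed substrate) falls to 0.0526 of c(right-handed substrate), and with the right-handed substrate near half of the total charged I took 2.63% of that total as the crossing line.

* whether the excess of right-handed substrate over left-handed substrate among what is left of the two reaches 90% by 40 min (no / yes)
* the highest excess of right-handed substrate over left-handed substrate among what is left of the two up to 40 min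

| flask | left-handed substrate | right-handed substrate | solid reagent | precatalyst | remark | time |
|---|---|---|---|---|---|---|
| midnight | 0.034 M | 0.034 M | 0.15 M | 2.5 mM | run made earlier |  |
| spring | 0.075 M | 0.075 M | 0.15 M | 2.5 mM | run made earlier |  |
| flask | 0.050 M | 0.050 M | 0.150 M | 2.5 mM |  | 40 min |

| run | time / min | right-handed substrate / % | left-handed substrate / % |
|---|---|---|---|
| midnight | 6.00 | 48 | 45 |
| midnight | 12.0 | 48 | 29 |
| midnight | 20.0 | 51 | 4 |
| midnight | 25.0 | 49 | 2 |
| midnight | 30.0 | 46 | 0 |
| midnight | 40.0 | 45 | 0 |
| spring | 2.50 | 49 | 51 |
| spring | 8.00 | 50 | 44 |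
| spring | 15.0 | 50 | 34 |
| spring | 20.0 | 47 | 24 |
| spring | 30.0 | 48 | 3 |
| spring | 40.0 | 46 | 4 |

(readings scatter by 1.5 percentage points)

- I read the left-handed substrate falling by 0.00199 M min⁻¹ in midnight and 0.00280 M min⁻¹ in spring, a slope that grew 1.41-fold while the charge grew 2.21-fold, so I interpolated on the charge and took 0.00231 M min⁻¹ for the flask.
- I drew the flask's curve flat at first, with a knee at 4.29 min from the midnight line run backwards, then straight down through the crossing line at 24.8 min and to zero at 26.0 min, which came earlier than 40 min, so I expected the excess to level off near 100%, as midnight read at 30.0 min.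
- The forecast said yes with a top of 99%, under the level I had taken from midnight, holding that in the flask “it should avoid that stall” seen in spring.

    free catalyst + left-handed substrate ⇌ catalyst intermediate A (K = 160 M⁻¹, k = 5000 M⁻¹ min⁻¹)
    free catalyst + right-handed substrate ⇌ catalyst intermediate B (K = 8.00 M⁻¹, k = 1100 M⁻¹ min⁻¹)
    partner + catalyst intermediate A → free catalyst + left-handed product (k = 300 M⁻¹ min⁻¹)
    partner + catalyst intermediate B → free catalyst + right-handed product (k = 23.0 M⁻¹ min⁻¹)
    left-handed product ⇌ right-handed product (k = 0.390 min⁻¹)
    partner + precatalyst → free catalyst + spent reagent (k = 1.80 M⁻¹ min⁻¹)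
    solid reagent ⇌ partner, rate k7*(cs7 - [partner]) while solid is left; crystals form when [partner] > cs7 (solubility = 40.0 mM, k = 0.110 min⁻¹)

- The flask gave yes with a top of 100%, and it passed the wanted excess at 24.5 min with the right-handed substrate still at 49.1% of the two substrates charged together. At 20.0 min the flask's left-handed substrate still stood 9 percentage points above the crossing line of 2.63%. In spring the last reading of left-handed substrate, 4% at 40.0 min, stood 1.4 points above that line, against a scatter of 1.5 points, for a read excess of 84.0%.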